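## Structural features

The target 22 is an achiral, tetrabrominated diphenyl ether: two benzene rings joined by a single oxygen bridge, with no stereocentre, so no question of configuration arises. Ring A is pentasubstituted: C1 carries the free hydroxyl, C2 the bridging oxygen, C3 and C5 bromine, C4 a methoxy group wedged between the two bromines, and C6 the only hydrogen. Ring B is a 2,4-dibromophenyl group bound to the ether oxygen through C1', with bromine at C2' and C4'. The fragile features are the four aryl C–Br bonds, which rule out hydrogenolysis, alkyllithium reagents and low-valent palladium or nickel once they are present, and the hydroquinone-type oxygenation of ring A, which makes its phenols prone to oxidation. The real difficulty is regiochemical and steric: the ether oxygen lies between an oxygen and a bromine on ring A and beside a bromine on ring B, so joining two fully brominated halves would be a doubly ortho-hindered O-arylation with competing C–Br sites, and on ring A three oxygens must be told apart while bromine is kept away from C6. The key step exploits the fact that the sequence C2'(Br)–C3'(H)–C4'(Br)–C5'(H) of ring B is the C3–C4–C5–C6 chain of 3,5-dibromo-2-pyrone 3, while C1' and C6' can come from an ethynyl group already bonded to the ring A oxygen, so ring B is grown on that oxygen instead of being attached to it. A second feature is used afterwards: C3 and C5 of ring A are the two positions ortho to the C4 oxygen, whose para position is occupied, so a free C4 hydroxyl can direct both ring A bromines.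

## Logic of the disconnections

22 ⇒ 20. The O–CH2 bond of a benzyl group on the C1 oxygen is cut. The C1 hydroxyl has to stay masked until all bromines are in place, because a free C1 hydroxyl would steer an electrophile to C6. The gain is that 20 has every substituent placed and all three oxygens differentiated. The demand on the forward step is an ether cleavage that leaves four C–Br bonds and the crowded methyl ether alone, which points to a Lewis acid with a cation trap and excludes hydrogenolysis.

20 ⇒ 19. The O–CH3 bond at C4 is cut. The C4 oxygen must be a free hydroxyl during bromination and can only be methylated afterwards. In 19 it is the only free hydroxyl, so alkylation is unambiguous. The forward step must alkylate an acidic, doubly ortho-brominated phenol, which calls for a small electrophile.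

19 ⇒ 17. The C3–Br and C5–Br bonds are cut. Both are ortho to the C4 hydroxyl and the para position is blocked by the C1 oxygen, so the free phenol itself directs them. The gain is a ring A free of halogen, which allows strong base earlier in the route. The forward step must brominate twice, including the C3 position between hydroxyl and aryloxy group, without oxidising the para-alkoxyphenol and without touching C6 or ring B.

17 ⇒ 16. The O–Si bond at the C4 oxygen is cut. A bulky silyl ether is the orthogonal partner of the benzyl ether and keeps the C4 oxygen inert to carbonate, alkyllithium and heat. The forward step needs fluoride cleavage that spares the benzyl ether, the diaryl ether and the C–Br bonds.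

16 ⇒ 14 + 3. The C1'–C2' and C5'–C6' bonds of ring B are cut, and the carboxyl bridge of 3 is restored. This avoids any hindered O-arylation with a polybrominated arene and fixes both ring B bromines by connectivity. Ring B shrinks to a two-carbon alkyne on oxygen plus a one-step heterocycle. The forward step must join the oxygen-bearing alkyne carbon to C3 of 3, run faster than 14 decomposes, and end with decarboxylative aromatisation.

3 ⇒ 1. The two C–Br bonds of 3 are cut, one back to C–H at C3 and one back to the carboxyl carbon at C5. This leads to a cheap commodity acid. The forward step must combine electrophilic bromination with ipso-bromodecarboxylation in one flask.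

14 ⇒ 11. The second π bond of the alkyne and its terminal C–H are traced back to two C–Cl bonds and a vinylic C–H, a formal twofold loss of hydrogen halide. The gain is that a labile ynol ether is replaced by a robust, storable halovinyl ether. The forward step needs two equivalents of alkyllithium, acceptable only because ring A has no halogen at this stage, and low temperature to avoid metallation at the benzylic position or attack at silicon.

11 ⇒ 8 + 9. The O–C(vinyl) bond is cut. This is the most direct way to put a two-carbon unit at the alkyne oxidation level on a phenol oxygen, and it reduces the fragment to a phenol and a commodity solvent. The forward step must generate 10 from 9 in the flask with a base mild enough for the aryl silyl ether, and the phenoxide must add to it once and with anti protonation.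

8 ⇒ 6. The C2–O bond of ring A is traced back to a C–CHO bond. A 1,2,4-trioxygenated benzene with three different oxygens is hard to get by selective protection of a triol, whereas the formyl group marks the position unambiguously. The forward step requires aryl migration in a peracid oxidation, which the ortho-alkoxy group secures, and a mild cleavage of 7.

6 ⇒ 5. The O–CH2 bond of the benzyl group at the future C1 oxygen is cut. In 5 only one hydroxyl is free, so no selectivity question arises. The forward step must alkylate a chelated, aldehyde-flanked hydroxyl under conditions that leave the aryl silyl ether in place.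

5 ⇒ 4. The O–Si bond at the future C4 oxygen is cut, which leads to a commercial dihydroxybenzaldehyde. The two hydroxyls of 4 differ, because one is hydrogen-bonded to the formyl group and flanked by it. The forward step must silylate the remote hydroxyl only, which a bulky silyl chloride in slight excess should achieve.

## Other disconnections considered

Alternative 1: The cut runs through ring A itself (C3–C4, C1–C2 and C1–C6) and leads to three components: the vinyl(methoxy)carbene complex of zerovalent chromium A3, (CO)5Cr=C(OMe)CH=CH2; the ethynyl ether A2, which derives from 2,4-dibromophenol A4; and one carbonyl ligand of A3. In the forward sense a Dötz benzannulation would insert A2 into the carbene, take up the carbonyl ligand and electrocyclise to 2-(2,4-dibromophenoxy)-4-methoxyphenol A1.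
- In its favour: the step is highly convergent, and ring A emerges with all three oxygens in place and already differentiated (free C1 hydroxyl, C4 methoxy). On this point it is better than the chosen plan, which needs two protecting groups and a separate methylation.
- Against it, making A2: the halovinyl ether route from A4 to A2 needs an alkyllithium, which would also attack the two aryl bromides by halogen–metal exchange. The chosen plan avoids this because 14 carries no halogen.
- Against it, the annulation: regiochemistry with alkoxyalkynes is governed by electronics as well as sterics and is less predictable than for simple terminal alkynes. A stoichiometric chromium carbonyl complex also brings toxic waste.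
- Against it, the end game: A1 has its free hydroxyl at C1 and its methoxy at C4, the reverse of what is needed to direct bromine to C3 and C5. A free C1 hydroxyl would send the electrophile to C6, so the hydroxyl would have to be masked and two brominations forced ortho to a methoxy group, one of them at the crowded C3.
- Comparison: both plans build a ring around an ynol ether, this one through a metallacycle and vinylketene, the chosen one through a metal-free pericyclic sequence. On paper this alternative is shorter by a few steps, but it carries two steps of doubtful feasibility where the chosen plan has one.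

Alternative 2: No skeletal bond is cut. The four C–Br bonds (C3, C5, C2', C4') are removed together, leading to the halogen-free ester (4-hydroxy-2-phenoxyphenyl) pivalate A5. In the forward sense four equivalents of bromine A7 would convert A5 into [3,5-dibromo-2-(2,4-dibromophenoxy)-4-hydroxyphenyl] pivalate A6 by four electrophilic substitutions. Methylation and ester cleavage would then give 22.
- In its favour: A5 should be accessible from halogen-free partners by a standard copper-mediated etherification, with no chemoselectivity problem among aryl halides, and one operation makes four bonds. On step economy it is clearly better than the chosen plan.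
- On ring A regiocontrol it is the equal of the chosen plan, since it uses the same free C4 hydroxyl. Its pivalate deactivates C6 more than the benzyl ether of 17 does, which is a further point in its favour.
- Against it: ring B must take up exactly two bromines, para and one ortho, through an ether oxygen whose donor strength falls as ring A is brominated. The para substitution should be easy, but the ortho one would compete with a third substitution at C6' and with attack at C6. The outcome rests on rate differences between closely related polybrominated congeners that are hard to separate, and any excess of A7 adds to the risk of over-bromination.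
- Comparison: in the chosen plan the ring B pattern is fixed by the connectivity of 3 rather than by relative rates. Mechanistically this alternative is four consecutive electrophilic substitutions against one cycloaddition.

Alternative 3: The cut removes the C2–O and C3–Br bonds of ring A together and leads to 3-methoxybenzyne A9, 2,4-dibromophenol A4 and the positive-bromine donor tetrabromomethane A10. In the forward sense fluoride would release A9 from 3-methoxy-2-(trimethylsilyl)phenyl trifluoromethanesulfonate A8. The phenoxide of A4 would add at the aryne carbon remote from the methoxy group (the future C2), and the aryl anion formed next to the methoxy group (the future C3) would take bromine from A10 to give 2-bromo-1-(2,4-dibromophenoxy)-3-methoxybenzene A11.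
- In its favour: the most congested part of the target, the ether oxygen with its flanking bromine next to the methoxy group, is made in one metal-free step. The orientation of additions to 3-alkoxyarynes is dependable, and on this bond set the plan is at least the equal of the chosen one.
- Ring B is simply bought as A4, which is better than building it.
- Against it, the end game: A11 still lacks the C1 hydroxyl and the C5 bromine. C1 is para to the methoxy group and is the natural site for an electrophile, so oxygen would have to be brought in there by a multistep C–H functionalisation. Once a C1 hydroxyl exists, bromine is steered to C6 and not to C5.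
- Against it, the key step: a weakly nucleophilic, hindered phenoxide must outrun other nucleophiles for the aryne, and proton capture by the aryl anion competes with bromine transfer.
- Comparison: a polar aryne addition with halogen transfer against a pericyclic ring synthesis. With about three steps to A8 and at least four after A11, the step count is no lower than that of the chosen plan, and the regiocontrol at the end is weaker.

Key step: step 7

Remark on the chemistry: 14 is assumed to be unstable on storage and is used as a freshly prepared solution; 15 forms as a racemate whose two stereocentres vanish in the same step; joining the oxygen-bearing alkyne carbon to C3 of 3 maps onto the 2,4-dibromo pattern of ring B (the reverse orientation would give 3,5), so the structures of 14, 3 and 16 are mutually consistent.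

## Route

Step 1
Reactants: 1 coumalic acid (2-oxo-2H-pyran-5-carboxylic acid)
Product: 3 3,5-dibromo-2H-pyran-2-one, via 3-bromocoumalic acid 2 (not isolated)
Conditions: NBS (2.5 equiv), LiOAc, MeCN–H2O, rt
Reagents that add atoms: N-bromosuccinimide, O=C1CCC(=O)N1Br
Why: Electrophilic bromination at C3 and Hunsdiecker-type ipso-bromodecarboxylation of the lithium carboxylate at C5 should occur in one flask, since C3 and C5 are the nucleophilic carbons of the 2-pyrone; the order of the two bromine transfers does not change the product.

Step 2
Reactants: 4 2,5-dihydroxybenzaldehyde
Product: 5 2-hydroxy-5-[(triisopropylsilyl)oxy]benzaldehyde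
Conditions: TIPSCl (1.05 equiv), imidazole, CH2Cl2, 0 °C to rt
Reagents that add atoms: chlorotri(propan-2-yl)silane, CC(C)[Si](Cl)(C(C)C)C(C)C
Why: Regioselective O-silylation; the C2 hydroxyl is hydrogen-bonded to the aldehyde and flanked by it, so the bulky silyl chloride should react only at the remote C5 hydroxyl.

Step 3
Reactants: 5 2-hydroxy-5-[(triisopropylsilyl)oxy]benzaldehyde
Product: 6 2-(benzyloxy)-5-[(triisopropylsilyl)oxy]benzaldehyde
Conditions: BnBr, K2CO3, acetone, 56 °C
Reagents that add atoms: benzyl bromide, BrCc1ccccc1
Why: Williamson etherification of the acidic salicylaldehyde hydroxyl; the hindered aryl silyl ether should survive carbonate in acetone.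

Step 4
Reactants: 6 2-(benzyloxy)-5-[(triisopropylsilyl)oxy]benzaldehyde
Product: 8 2-(benzyloxy)-5-[(triisopropylsilyl)oxy]phenol, via aryl formate 7 (not isolated)
Conditions: mCPBA, CH2Cl2, 0 °C to rt; then Et3N, MeOH, rt
Reagents that add atoms: 3-chloroperoxybenzoic acid, O=C(OO)c1cccc(Cl)c1
Why: Dakin-type Baeyer–Villiger oxidation; the electron-rich ortho-alkoxy aryl group migrates in preference to hydride to give formate 7, which amine-catalysed methanolysis should cleave without harming the silyl ether.

Step 5
Reactants: 8 2-(benzyloxy)-5-[(triisopropylsilyl)oxy]phenol; 9 trichloroethylene
Product: 11 1-(benzyloxy)-2-{[(E)-1,2-dichloroethenyl]oxy}-4-[(triisopropylsilyl)oxy]benzene, via dichloroacetylene 10 (not isolated)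
Conditions: K2CO3, dry DMF, 70 °C, argon
Reagents that add atoms: none
Why: Base-mediated dehydrochlorination of 9 gives dichloroacetylene 10 in solution, and the phenoxide of 8 adds to it with anti protonation to give the (E)-1,2-dichlorovinyl ether, the standard precursor of alkynyl ethers.

Step 6
Reactants: 11 1-(benzyloxy)-2-{[(E)-1,2-dichloroethenyl]oxy}-4-[(triisopropylsilyl)oxy]benzene
Product: 14 1-(benzyloxy)-2-(ethynyloxy)-4-[(triisopropylsilyl)oxy]benzene, via chloroethynyl ether 12 (not isolated), via lithium aryloxyacetylide 13 (not isolated)
Conditions: n-BuLi (2.3 equiv), THF, −78 to −40 °C; then H2O, −78 °C; cold extraction into toluene, used at once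
Reagents that add atoms: none
Why: Alkyllithium-induced β-elimination of HCl gives chloroalkyne 12, chlorine–lithium exchange gives acetylide 13, and cold protonation gives the terminal ynol ether; ring A has no halogen, and at −78 °C neither the benzylic position nor the hindered silicon should be attacked.

Step 7
Reactants: 14 1-(benzyloxy)-2-(ethynyloxy)-4-[(triisopropylsilyl)oxy]benzene; 3 3,5-dibromo-2H-pyran-2-one
Product: 16 1-(benzyloxy)-2-(2,4-dibromophenoxy)-4-[(triisopropylsilyl)oxy]benzene, via bridged lactone 15 (not isolated)
Conditions: 3 (1.5 equiv), BHT (cat.), toluene, 100 °C, sealed tube
Reagents that add atoms: none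
Why: A thermal inverse-electron-demand Diels–Alder reaction between the electron-poor diene 3 and the electron-rich ynol ether 14 gives the bridged lactone 15, which loses CO2 by cycloreversion; the closest known reaction type is the 2-pyrone–alkyne cycloaddition/decarboxylation route to benzenes, in which brominated 2-pyrones serve as ambiphilic dienes. Ring B is closed by a concerted, asynchronous, suprafacial [4+2] addition across C3 and C6 of 3 that makes C1'–C2' and C5'–C6' in one event, so no exo or endo ring-closure mode is involved, and the lactone bridge of 15 is only transient. The two bridgehead stereocentres of 15 form as a racemate with a relative configuration dictated by the bicyclic frame, and both vanish on aromatisation, so no stereocontrol is needed. The selectivity required is regiochemical: the oxygen-bearing alkyne carbon must bond to C3 of 3. This should follow from the polarisation of both partners, because the terminal carbon of 14 has the largest HOMO coefficient and C6 of 3, the terminus of the dienyl ester, the largest LUMO coefficient, so the C6–CH bond leads and the oxygen-substituted carbon closes onto C3. The same orientation places a donor substituent next to the former C3 in additions of enol ethers to 3-bromo-2-pyrones. Loss of CO2 is driven by aromatisation and should be spontaneous at the reaction temperature. The benzyl and silyl ethers are inert to heat, and an excess of 3 should keep the bimolecular cycloaddition ahead of oligomerisation of 14.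

Step 8
Reactants: 16 1-(benzyloxy)-2-(2,4-dibromophenoxy)-4-[(triisopropylsilyl)oxy]benzene
Product: 17 4-(benzyloxy)-3-(2,4-dibromophenoxy)phenol
Conditions: Bu4NF (1.1 equiv), AcOH (1.1 equiv), THF, 0 °C
Reagents that add atoms: none
Why: Fluoride-induced Si–O cleavage driven by the strong Si–F bond; acetic acid buffering keeps the electron-rich phenoxide from air oxidation, and the benzyl ether, diaryl ether and C–Br bonds are inert.

Step 9
Reactants: 17 4-(benzyloxy)-3-(2,4-dibromophenoxy)phenol
Product: 19 4-(benzyloxy)-2,6-dibromo-3-(2,4-dibromophenoxy)phenol, via C5 monobromophenol 18 (not isolated)
Conditions: NBS (2.1 equiv), i-Pr2NH (cat.), CH2Cl2, 0 °C, dark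
Reagents that add atoms: N-bromosuccinimide, O=C1CCC(=O)N1Br
Why: Electrophilic aromatic substitution directed by the free hydroxyl, whose para position is blocked, so both bromines should enter ortho (the less hindered C5 first, then C3, both also activated by the aryloxy group); C6 is meta to the hydroxyl and ring B is deactivated by its two bromines.

Step 10
Reactants: 19 4-(benzyloxy)-2,6-dibromo-3-(2,4-dibromophenoxy)phenol
Product: 20 1-(benzyloxy)-3,5-dibromo-2-(2,4-dibromophenoxy)-4-methoxybenzene
Conditions: MeI, K2CO3, acetone, 40 °C
Reagents that add atoms: iodomethane, CI
Why: Williamson O-methylation of the acidic 2,6-dibromophenol; the small electrophile should tolerate the two flanking bromines.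

Step 11
Reactants: 20 1-(benzyloxy)-3,5-dibromo-2-(2,4-dibromophenoxy)-4-methoxybenzene
Product: 22 3,5-dibromo-2-(2,4-dibromophenoxy)-4-methoxyphenol, via aryloxydichloroborane 21 (not isolated)
Conditions: BCl3 (2 equiv), pentamethylbenzene (3 equiv), CH2Cl2, −78 °C; then H2O
Reagents that add atoms: none
Why: Lewis-acid cleavage of the benzyl ether through the O–BCl2 species 21, with pentamethylbenzene trapping the benzyl cation by Friedel–Crafts alkylation; at −78 °C the methyl ether and the four C–Br bonds, which hydrogenolysis would endanger, should remain untouched.

## Compound list

1 | coumalic acid (2-oxo-2H-pyran-5-carboxylic acid) | O=C(O)c1ccc(=O)oc1 | starting material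
2 | 3-bromo-2-oxo-2H-pyran-5-carboxylic acid (3-bromocoumalic acid; not isolated) | O=C(O)c1cc(Br)c(=O)oc1 | intermediate
3 | 3,5-dibromo-2H-pyran-2-one | O=c1occ(Br)cc1Br | intermediate
4 | 2,5-dihydroxybenzaldehyde | O=Cc1cc(O)ccc1O | starting material
5 | 2-hydroxy-5-[(triisopropylsilyl)oxy]benzaldehyde | O=Cc1cc(O[Si](C(C)C)(C(C)C)C(C)C)ccc1O | intermediate
6 | 2-(benzyloxy)-5-[(triisopropylsilyl)oxy]benzaldehyde | O=Cc1cc(O[Si](C(C)C)(C(C)C)C(C)C)ccc1OCc1ccccc1 | intermediate
7 | 2-(benzyloxy)-5-[(triisopropylsilyl)oxy]phenyl formate (not isolated) | O=COc1cc(O[Si](C(C)C)(C(C)C)C(C)C)ccc1OCc1ccccc1 | intermediate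
8 | 2-(benzyloxy)-5-[(triisopropylsilyl)oxy]phenol | Oc1cc(O[Si](C(C)C)(C(C)C)C(C)C)ccc1OCc1ccccc1 | intermediate
9 | trichloroethylene | ClC=C(Cl)Cl | starting material
10 | dichloroacetylene (not isolated) | ClC#CCl | intermediate
11 | 1-(benzyloxy)-2-{[(E)-1,2-dichloroethenyl]oxy}-4-[(triisopropylsilyl)oxy]benzene | Cl/C=C(/Cl)Oc1cc(O[Si](C(C)C)(C(C)C)C(C)C)ccc1OCc1ccccc1 | intermediate
12 | 1-(benzyloxy)-2-[(chloroethynyl)oxy]-4-[(triisopropylsilyl)oxy]benzene (not isolated) | ClC#COc1cc(O[Si](C(C)C)(C(C)C)C(C)C)ccc1OCc1ccccc1 | intermediate
13 | {[2-(benzyloxy)-5-(triisopropylsilyloxy)phenoxy]ethynyl}lithium (not isolated) | [Li]C#COc1cc(O[Si](C(C)C)(C(C)C)C(C)C)ccc1OCc1ccccc1 | intermediate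
14 | 1-(benzyloxy)-2-(ethynyloxy)-4-[(triisopropylsilyl)oxy]benzene | C#COc1cc(O[Si](C(C)C)(C(C)C)C(C)C)ccc1OCc1ccccc1 | intermediate
15 | 5-[2-(benzyloxy)-5-(triisopropylsilyloxy)phenoxy]-4,7-dibromo-2-oxabicyclo[2.2.2]octa-5,7-dien-3-one (racemic; relative configuration fixed by the bicyclic frame; one enantiomer drawn; not isolated) | O=C1O[C@H]2C=C(Oc3cc(O[Si](C(C)C)(C(C)C)C(C)C)ccc3OCc3ccccc3)[C@]1(Br)C=C2Br | intermediate
16 | 1-(benzyloxy)-2-(2,4-dibromophenoxy)-4-[(triisopropylsilyl)oxy]benzene | Brc1ccc(Oc2cc(O[Si](C(C)C)(C(C)C)C(C)C)ccc2OCc2ccccc2)c(Br)c1 | intermediate
17 | 4-(benzyloxy)-3-(2,4-dibromophenoxy)phenol | Oc1ccc(OCc2ccccc2)c(Oc2ccc(Br)cc2Br)c1 | intermediate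
18 | 4-(benzyloxy)-2-bromo-5-(2,4-dibromophenoxy)phenol (not isolated) | Oc1cc(Oc2ccc(Br)cc2Br)c(OCc2ccccc2)cc1Br | intermediate
19 | 4-(benzyloxy)-2,6-dibromo-3-(2,4-dibromophenoxy)phenol | Oc1c(Br)cc(OCc2ccccc2)c(Oc2ccc(Br)cc2Br)c1Br | intermediate
20 | 1-(benzyloxy)-3,5-dibromo-2-(2,4-dibromophenoxy)-4-methoxybenzene | COc1c(Br)cc(OCc2ccccc2)c(Oc2ccc(Br)cc2Br)c1Br | intermediate
21 | [3,5-dibromo-2-(2,4-dibromophenoxy)-4-methoxyphenoxy]dichloroborane (not isolated) | COc1c(Br)cc(OB(Cl)Cl)c(Oc2ccc(Br)cc2Br)c1Br | intermediate
22 | 3,5-dibromo-2-(2,4-dibromophenoxy)-4-methoxyphenol | COc1c(Br)cc(O)c(Oc2ccc(Br)cc2Br)c1Br | target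

## Step count and risk

Total: 11 steps. Longest linear sequence: 10 steps (steps 2 to 11, from 4 to 22). Step 1 is a one-step side branch that supplies 3.

Steps least certain to work:

Step 7 (key step). The most likely failure is thermal oligomerisation or adventitious hydration of the terminal ynol ether running ahead of the bimolecular cycloaddition, or partial addition in the reverse orientation. The step needs heat and relies on frontier-orbital polarisation alone for its regiochemistry. Fallback: give up the de novo construction of ring B and form the diaryl ether by Chan–Lam O-arylation of phenol 8 with (2,4-dibromophenyl)boronic acid, using Cu(OAc)2 (divalent copper), pyridine, 4 Å molecular sieves, CH2Cl2, air, rt. Aryl bromides are inert to this copper chemistry and the room-temperature conditions spare the silyl ether. The fallback sets out from 8 and comes back at 16; it makes no compound outside the compound list and is entered as F0.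

Step 6. The most likely failure is decomposition of the terminal ynol ether during isolation (polymerisation on concentration, hydration on silica), with benzylic metallation by excess alkyllithium as a lesser risk if the temperature rises. Fallback: quench acetylide 13 with chlorotrimethylsilane instead of water to give {[2-(benzyloxy)-5-(triisopropylsilyloxy)phenoxy]ethynyl}trimethylsilane F2. This lacks the reactive terminus and should tolerate chromatography and storage. Brief K2CO3/MeOH at 0 °C just before the cycloaddition then frees the terminal alkyne. The fallback sets out from 11 (through 13 in the flask) and comes back at 14.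

Step 5. The most likely failure is carbonate-induced loss of the aryl silyl group in hot DMF followed by vinylation of the wrong oxygen. The step also passes through hazardous dichloroacetylene. Fallback: a formate-based two-carbon homologation. The peracid oxidation of 6 is stopped at aryl formate 7, isolated after a neutral work-up without methanolysis. Ramirez (Corey–Fuchs-type) dibromomethylenation (CBr4, PPh3, Et3N, CH2Cl2, 0 °C) converts it into 1-(benzyloxy)-2-[(2,2-dibromoethenyl)oxy]-4-[(triisopropylsilyl)oxy]benzene F1. n-BuLi (2.2 equiv, THF, −78 °C) then gives acetylide 13 by elimination and bromine–lithium exchange, and water gives 14. The fallback sets out from 6 and comes back at 14.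

Step 9. The most likely failure is oxidation of the para-alkoxyphenol towards a quinone with loss of the benzyl group, or bromination spilling over to C6, because 17 is a very electron-rich hydroquinone monoether. Fallback: replace the benzyl group by an electron-withdrawing acyl group before bromination. From 16, BCl3/pentamethylbenzene (CH2Cl2, −78 °C) should give 2-(2,4-dibromophenoxy)-4-[(triisopropylsilyl)oxy]phenol F3. Pivaloyl chloride/Et3N/DMAP then gives 2-(2,4-dibromophenoxy)-4-[(triisopropylsilyl)oxy]phenyl pivalate F4, and Bu4NF/AcOH gives 2-(2,4-dibromophenoxy)-4-hydroxyphenyl pivalate F5. NBS (2 equiv) should convert this into [3,5-dibromo-2-(2,4-dibromophenoxy)-4-hydroxyphenyl] pivalate A6, the compound that alternative 2 would reach another way. MeI/K2CO3 gives 3,5-dibromo-2-(2,4-dibromophenoxy)-4-methoxyphenyl pivalate F6, and K2CO3/MeOH removes the ester. The fallback sets out from 16 and comes back at 22.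

Step 11. The most likely failure is competing demethylation of the crowded C4 methyl ether, which is twisted out of conjugation by its two bromine neighbours and therefore more Lewis basic, or C-benzylation of the product if the cation trap is outrun. Fallback: change the order of events. Debenzylate 19, before the methyl ether exists (BCl3, pentamethylbenzene, CH2Cl2, −78 °C), to give 3,5-dibromo-2-(2,4-dibromophenoxy)benzene-1,4-diol F7. Then methylate only the more acidic hydroxyl, the one flanked by two bromines, with (trimethylsilyl)diazomethane in toluene–MeOH under argon. The fallback sets out from 19 and comes back at 22.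

## Further compounds

F0 | step 7 | none | none
F1 | step 5 | 1-(benzyloxy)-2-[(2,2-dibromoethenyl)oxy]-4-[(triisopropylsilyl)oxy]benzene | BrC(Br)=COc1cc(O[Si](C(C)C)(C(C)C)C(C)C)ccc1OCc1ccccc1
F2 | step 6 | {[2-(benzyloxy)-5-(triisopropylsilyloxy)phenoxy]ethynyl}trimethylsilane | C[Si](C)(C)C#COc1cc(O[Si](C(C)C)(C(C)C)C(C)C)ccc1OCc1ccccc1
F3 | step 9 | 2-(2,4-dibromophenoxy)-4-[(triisopropylsilyl)oxy]phenol | Oc1ccc(O[Si](C(C)C)(C(C)C)C(C)C)cc1Oc1ccc(Br)cc1Br
F4 | step 9 | 2-(2,4-dibromophenoxy)-4-[(triisopropylsilyl)oxy]phenyl pivalate | CC(C)(C)C(=O)Oc1ccc(O[Si](C(C)C)(C(C)C)C(C)C)cc1Oc1ccc(Br)cc1Br
F5 | step 9 | 2-(2,4-dibromophenoxy)-4-hydroxyphenyl pivalate | CC(C)(C)C(=O)Oc1ccc(O)cc1Oc1ccc(Br)cc1Br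
F6 | step 9 | 3,5-dibromo-2-(2,4-dibromophenoxy)-4-methoxyphenyl pivalate | COc1c(Br)cc(OC(=O)C(C)(C)C)c(Oc2ccc(Br)cc2Br)c1Br
F7 | step 11 | 3,5-dibromo-2-(2,4-dibromophenoxy)benzene-1,4-diol | Oc1cc(Br)c(O)c(Br)c1Oc1ccc(Br)cc1Br
A1 | alternative 1 | 2-(2,4-dibromophenoxy)-4-methoxyphenol | COc1ccc(O)c(Oc2ccc(Br)cc2Br)c1
A2 | alternative 1 | 2,4-dibromo-1-(ethynyloxy)benzene | C#COc1ccc(Br)cc1Br
A3 | alternative 1 | pentacarbonyl[methoxy(vinyl)carbene]chromium, (CO)5Cr=C(OMe)CH=CH2 | C=CC(OC)=[Cr](=C=O)(=C=O)(=C=O)(=C=O)=C=O
A4 | alternative 1 | 2,4-dibromophenol | Oc1ccc(Br)cc1Br
A5 | alternative 2 | (4-hydroxy-2-phenoxyphenyl) pivalate | CC(C)(C)C(=O)Oc1ccc(O)cc1Oc1ccccc1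
A6 | alternative 2 | [3,5-dibromo-2-(2,4-dibromophenoxy)-4-hydroxyphenyl] pivalate | CC(C)(C)C(=O)Oc1cc(Br)c(O)c(Br)c1Oc1ccc(Br)cc1Br
A7 | alternative 2 | bromine | BrBr
A8 | alternative 3 | 3-methoxy-2-(trimethylsilyl)phenyl trifluoromethanesulfonate | COc1cccc(OS(=O)(=O)C(F)(F)F)c1[Si](C)(C)C
A9 | alternative 3 | 3-methoxybenzyne | COC1=CC=CC#C1
A10 | alternative 3 | tetrabromomethane | BrC(Br)(Br)Br
A11 | alternative 3 | 2-bromo-1-(2,4-dibromophenoxy)-3-methoxybenzene | COc1cccc(Oc2ccc(Br)cc2Br)c1Br
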